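The runs were computed with made-up constants; the scatter is artificial.

3 numbers are asked, and I reckoned each by building the flask up one process at a time.

| flask | solid substrate | partner | remark | time |
|---|---|---|---|---|
| violet | 39 mM | 3.6 equiv | run made earlier |  |
| delta | 39 mM | 1.00 equiv |  | 1.5 h |
| beta | 39 mM | 1.20 equiv |  | 1.5 h |
| theta | 39 mM | 2.50 equiv |  | 1.5 h |

violet run (percent of the solid substrate charged)

| time / min | first product / % | solid substrate / % |
|---|---|---|
| 6.00 | 8 | 82 |
| 20.0 | 41 | 45 |
| 30.0 | 57 | 21 |
| 50.0 | 74 | 0 |
| 60.0 | 69 | 0 |
| 90.0 | 52 | 0 |

(scatter of a reading: 1.5 percentage points)

- as a solid, counted per litre of solution: solid substrate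
- the numbers in the tables scatter by 1.5 percentage points (one standard deviation)
- at the start none of the solid substrate is in solution

1. final first product, as a percentage of the solid substrate charged, for each flask in turn (delta, beta, theta)

I began with the main step. In violet the solid fell by 0.0254 min⁻¹ of the charge between 6.00 min and 30.0 min, and at the first reading 10.0% of the charge was neither solid nor product. I read that gap as dissolved material on its way to product, and I assumed the solid enters solution at this pace whatever the partner. That gave a main-step constant per equivalent of partner, and a mean time for product in the flask, counted from half the clearing time:

main constant = 0.0706 min⁻¹; mean time = 70.3 min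

Second-order reckoning then left unconverted 16.8% in delta, 8.93% in beta and 0.0350% in theta.

Next came the loss. Once violet's solid read 0% at 50.0 min, its first product readings fell at 0.00882 min⁻¹, which I treated as a pseudo-first-order decay under excess partner. Dividing by the partner left gives the loss constant, the decay of first product per equivalent of partner left. I went round twice. With 2.60 left it was 0.00339 min⁻¹. Counting each lost share as partner used, 2.23 were left, and the constant became 0.00396 min⁻¹.

The same two rounds served each flask, the second taking half the loss out of the partner:

first product = converted share × exp(−loss constant × partner left × mean time)

delta: 79.4%, then 79.9%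

beta: 84.0%, then 84.9%

theta: 65.9%, then 69.1%

The forecast, reading “a saturated solution (about 4 mM) reacting with the partner”, gave 44%, 52% and 69%, lower than mine for delta and beta, and level with mine for theta.

The flasks gave 76.1%, 81.4% and 68.4%.

    starting material + partner → first product (k = 0.0362 M⁻¹ s⁻¹)
    partner + first product → double product (k = 0.00146 M⁻¹ s⁻¹)
    partner + first product → over-reaction product (k = 3.04 × 10⁻⁴ M⁻¹ s⁻¹)
    solid substrate ⇌ starting material, rate k4*(cs4 - [starting material]) while solid is left; crystals form when [starting material] > cs4 (solubility = 27.0 mM, k = 7.49 × 10⁻⁴ s⁻¹)

In delta at 1.50 h, starting material stood at 18.3% with partner at 12.7% of its own charge. I put the loss constant to theta's second half, counting the 7.97% starting material as first product beside the 78.5% first product and taking the mean of the partner at the two times, and it gave 68.4%, against 68.4%. For beta's second half it gave a loss of 4.6 percentage points, and double and over-reaction product together rose by 4.4 points.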